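## Analysis of the target

The target is the p-coumarate of a daucane (carotane) diol, a trans-fused hydroazulene. The numbering used for the target and all intermediates is: cyclopentane ring C1–C5 (C1 quaternary with methyl C15, C4 a tertiary carbinol carrying isopropyl, C5 the ring-fusion CH) and cycloheptene ring C1, C5, C6 (ester oxygen), C7, C8 (methyl C14), C9, C10 with the C8=C9 double bond. The four stereocentres are C1 (R), C4 (R), C5 (S) and C6 (S). C15 and the C4 hydroxyl lie on one face of the cyclopentane; H5, the isopropyl group and the C6 oxygen lie on the other, so the ring fusion is trans and the C4/C6 diol is 1,3-anti. Sensitive groups are the E-cinnamate with its free phenol, the tertiary alcohol, and the C8=C9 alkene, which is β,γ to C6. At the C6 ketone level this alkene can move into conjugation, and the C4 carbinol/C6 ketone pair is a retro-aldol system. The hard points are the quaternary C1 next to the C5 stereocentre of a trans 5-7 fusion, the contiguous triad C4–C5–C6, and a trisubstituted alkene of defined position in a seven-membered ring. The feature the route exploits is that the seven-membered ring is a cyclohepta-1,4-diene in disguise. C8=C9 and the oxygenated C5–C6 edge (C5=C6 at the enone level) flank the C7 methylene, and the C1–C10 bond lies opposite, which is the retron of a divinylcyclopropane rearrangement of a C6–C7–C8 cyclopropane. C1–C5 with C15 is a 3-methylcyclopentenone.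

## Retrosynthetic reasoning

**C6–O ester bond (20 ⇐ 19 ⇐ 17 + 18).** The cinnamate and phenol are the most fragile parts, so the ester is made last. The acylation has to pick the secondary C6 hydroxyl of diol 17 over the tertiary C4 hydroxyl, which sterics secure. The phenol of acid 18 is carried as its acetate and released in the final step.

**C6 configuration (17 ⇐ 16).** The C6–H bond is cut back to ketone 16. This lets the C4 hydroxyl deliver hydride to C6 and fix the 1,3-anti relationship by a directed reduction, rather than relying on the weak facial bias of the seven-membered ring.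

**C4–isopropyl bond and C6 oxidation level (16 ⇐ 15 ⇐ 14).** The isopropyl group is cut from C4 of hydroxy ketone 14. With C5 already sp3 and trans-fused, both the C5–C6 bond and C15 shield one face of the C4 ketone, so the nucleophile must enter cis to H5. The C6 alcohol of 15 is then oxidised to 16; its configuration in 14 and 15 serves only as a relay.

**C6–O and C5–H bonds (14 ⇐ 12).** Both are cut back to the C5=C6 enone of dienone 12. A ligand-controlled conjugate borylation sets C6, and the enolate is protonated at C5 anti to the new boryl group. This is the event that makes the ring fusion trans. The conjugate addition is chemoselective for the enone and leaves C8=C9 alone.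

**C1–C10 bond (12 ⇐ 11, key disconnection).** Cutting C1–C10 and reconnecting C6–C8 turns the bicyclic dienone 12 into the cis-divinylcyclopropane 11. The forward 3,3-shift closes the seven-membered ring, creates quaternary C1 by chirality transfer from the cyclopropane, and places both alkenes by mechanism.

**C5–C6 bond (11 ⇐ 2 + 8).** The sp2–sp3 bond between the enone α-carbon and the cyclopropane is cut to iodoenone 2 and cyclopropyl iodide 8, joined by a Negishi coupling through 9 and 10 with retention at the cyclopropane carbon.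

**Cyclopropane and alkenes (8 ⇐ 7 ⇐ 6 ⇐ 5 ⇐ 3; 2 ⇐ 1).** The vinyl group comes from aldehyde 7. The C7 methylene is added to the Z-allylic alcohol 5 by a hydroxyl-directed asymmetric cyclopropanation, which sets the only reagent-derived stereocentres of the early route. Alcohol 5 comes from 3 by anti-carbomagnesiation/iodination, which fixes the cis relationship needed later. Iodoenone 2 comes from commercial enone 1.

## Alternatives that were turned down

Alternative 1: the textbook route, disconnecting C8=C9 by ring-closing metathesis. Forward: conjugate allylation of 1, trapping of the enolate at C5 with a β,γ-unsaturated C5 aldehyde to give diene A1, and metathesis to hydroxy ketone A2. Turned down for three reasons: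
- No practical catalytic asymmetric conjugate allylation creates the C1 quaternary centre, so a resolution would be needed.
- The trans C1/C5 relationship rests on the enolate distinguishing methyl from allyl on C1.
- C1, C5, C6 and C4 are set one at a time, and the alkene-bearing aldehyde isomerises easily.
The metathesis itself builds no stereocentre and only closes a ring whose difficulties were all solved before it.

Alternative 2: dearomatisation of the arene A3 (Birch reduction, cyclopropanation of the enol ether, oxidative ring enlargement) to the cycloheptadienone A4, which holds all seven ring carbons, both methyls and the C6 oxygen. A conjugate addition of an isopropyl-ketone homoenolate at C1 followed by aldol closure of C4–C5 would give A5. Turned down on mechanism: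
- The trigonal C5 of the ring enolate can be reached by the C2–C3–C4 tether only on the face where C2 sits. A trans fusion would need a torsion of more than 100° about C1–C5 next to the endocyclic enolate double bond. A5 is therefore the cis-fused C5 epimer of 16.
- C5 could be corrected only through a retro-aldol-prone enolate.
- The C7 protons of A4 are doubly activated, so base moves C8=C9 into conjugation and enolisation goes the wrong way.

Alternative 3: skeletal rearrangement of a decalin. The epoxy alcohol A6 (ring A six-membered: C1–C6) would give 16 in one semipinacol step by migration of C1 from C6 to C5, contracting ring A and enlarging ring B. Turned down on stereoelectronics and step economy: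
- In the cis-fused, hydroxyl-directed epoxide A6 the bond anti to the breaking C5–O bond is the exocyclic C6–C7 bond, so ring B would enlarge to a 6-7 system instead.
- Placing the hydroxyl trans to the epoxide makes the decalin trans and rigid, with the C1–C6 bond near 90° to the C5–O bond.
- Ionisation at the tertiary C4–O bond competes.
- Building A6 with its β,γ-unsaturated ring B costs as many steps as the target.

Key step: step 7

Assumption: in the ligand-controlled step 3 the ligand enantiomer written is the one expected to give the face drawn; the mirror-image ligand would be used if the sense proved opposite. In step 8 the ligand enantiomer is chosen to deliver (3aR,8R,8aS)-14.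

## Route

Step 1
Reactants: 1 3-methylcyclopent-2-en-1-one
Product: 2 2-iodo-3-methylcyclopent-2-en-1-one
Conditions: I2, pyridine, CH2Cl2, 0 °C to rt
Reagents that add atoms: iodine, II
Why: α-Iodination of an enone by the pyridine/iodine addition–elimination sequence (Johnson iodination); it gives the alkenyl iodide that serves as electrophile in step 6.

Step 2
Reactants: 3 prop-2-yn-1-ol
Product: 5 (2Z)-3-iodo-2-methylprop-2-en-1-ol, via magnesium chelate 4 (not isolated)
Conditions: MeMgBr (2.3 equiv), CuI (10 mol %), Et2O/THF, −10 °C to rt; then I2, −78 to 0 °C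
Reagents that add atoms: methylmagnesium bromide, C[Mg]Br; iodine, II
Why: Copper-catalysed anti-carbomagnesiation of the propargylic alkoxide puts methyl on C8 and magnesium on C6 cis to the alkoxymethyl group in chelate 4; iodinolysis with retention gives the Z iodide, which fixes the later cis relationship on the cyclopropane.

Step 3
Reactants: 5 (2Z)-3-iodo-2-methylprop-2-en-1-ol
Product: 6 [(1R,2R)-2-iodo-1-methylcyclopropyl]methanol
Conditions: Zn(CH2I)2·DME (from Et2Zn and CH2I2), (4R,5R)-2-butyl-N,N,N′,N′-tetramethyl-1,3,2-dioxaborolane-4,5-dicarboxamide (1.2 equiv), CH2Cl2, −10 °C to rt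
Reagents that add atoms: diiodomethane, ICI
Why: Hydroxyl-directed Simmons–Smith cyclopropanation with the Charette dioxaborolane as chiral controller; the addition is stereospecifically syn, so iodine and hydroxymethyl stay cis, and the (4R,5R) ligand should select the alkene face that gives the (1R,2R) product, by analogy with other 2,3-disubstituted allylic alcohols.

Step 4
Reactants: 6 [(1R,2R)-2-iodo-1-methylcyclopropyl]methanol
Product: 7 (1R,2R)-2-iodo-1-methylcyclopropane-1-carbaldehyde
Conditions: Dess–Martin periodinane, NaHCO3, CH2Cl2, 0 °C to rt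
Reagents that add atoms: none
Why: Dess–Martin oxidation of a primary alcohol; the aldehyde sits on a quaternary cyclopropane carbon, so it cannot epimerise.

Step 5
Reactants: 7 (1R,2R)-2-iodo-1-methylcyclopropane-1-carbaldehyde
Product: 8 (1R,2R)-1-ethenyl-2-iodo-1-methylcyclopropane
Conditions: Ph3PCH3Br, KN(SiMe3)2, THF, −78 to 0 °C; used as a solution (volatile)
Reagents that add atoms: methyltriphenylphosphonium bromide, C[P+](c1ccccc1)(c1ccccc1)c1ccccc1.[Br-]
Why: Wittig methylenation of a hindered aldehyde; it installs the C9=C10 vinyl group cis to the iodine-bearing carbon.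

Step 6
Reactants: 8 (1R,2R)-1-ethenyl-2-iodo-1-methylcyclopropane; 2 2-iodo-3-methylcyclopent-2-en-1-one
Product: 11 2-[(1R,2R)-2-ethenyl-2-methylcyclopropyl]-3-methylcyclopent-2-en-1-one, via cyclopropyllithium 9 (not isolated), via cyclopropylzinc chloride 10 (not isolated)
Conditions: tBuLi (2.1 equiv), Et2O, −78 °C; ZnCl2, THF, −78 to 0 °C; then 2, Pd(PtBu3)2 (5 mol %), THF, 25–40 °C
Reagents that add atoms: none
Why: Iodine–lithium exchange on a cyclopropyl iodide and transmetalation to zinc go with retention; Negishi coupling (zerovalent palladium with a bulky phosphine) with the α-iodoenone joins C6 to C5, and the mild temperature lets 11 be isolated before it rearranges.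

Step 7
Reactants: 11 2-[(1R,2R)-2-ethenyl-2-methylcyclopropyl]-3-methylcyclopent-2-en-1-one
Product: 12 (3aR)-3a,6-dimethyl-2,3,3a,4-tetrahydroazulen-1(7H)-one
Conditions: toluene (degassed, dilute, BHT), sealed tube, 110–140 °C
Reagents that add atoms: none
Why: Thermal divinylcyclopropane–cycloheptadiene (Cope, 3,3-sigmatropic) rearrangement, the closest known class being cis-2-vinylcyclopropyl cyclic enones that rearrange to fused cycloheptadienes. The C6–C8 cyclopropane bond breaks while C10 bonds to C1 and the π bonds shift to C5=C6 and C8=C9; release of ring strain drives it to completion. The seven-membered ring (C1, C5–C10) is closed by enlargement of the three-membered ring through a boat transition state, the only one that keeps both new ring alkenes cis. The one new stereocentre, quaternary C1, is set by chirality transfer: in the boat both alkenes lie over the cyclopropane, so C10 can reach only the face of C1=C5 turned towards the ring, and the (1R,2R) cyclopropane should give (R)-C1. The cis arrangement of the two alkenyl groups that this needs is secured by the Z geometry of 5 and the stereospecific steps 3 to 6. The selectivity needed is concerted rearrangement over homolytic opening of the cyclopropane, which would scramble its configuration; the C15 methyl points inward in the boat and raises the barrier, so heating is needed and the temperature is kept as low as conversion allows. The positions of both alkenes follow from the mechanism, so the C8=C9 regiochemistry needs no control. If the thermal reaction is slow, a Lewis acid on the enone oxygen can accelerate the shift, as known for 2-acyl-1,5-dienes.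

Step 8
Reactants: 12 (3aR)-3a,6-dimethyl-2,3,3a,4-tetrahydroazulen-1(7H)-one
Product: 14 (3aR,8R,8aS)-8-hydroxy-3a,6-dimethyl-3,3a,4,7,8,8a-hexahydroazulen-1(2H)-one, via boryl ketone 13 (not isolated)
Conditions: B2pin2, CuCl (5 mol %), NaOtBu (10 mol %), Tol-BINAP (6 mol %) of the handedness required for 14, MeOH (2 equiv), THF, 0 °C; then H2O2, pH 7 phosphate buffer, THF, 0 °C
Reagents that add atoms: hydrogen peroxide, OO
Why: Copper-catalysed enantioselective conjugate borylation of an enone, then oxidation of the C–B bond with retention. The two faces of the C5=C6 enone of 12 differ only in C15 methyl versus C10 methylene on C1, so the ligand rather than the substrate should decide C6; the copper enolate is then protonated at C5 anti to the boryl group (held out of plane by allylic 1,3-strain with the enolate oxygen) and anti to C15, which puts H5 trans to C15 and makes the ring fusion trans. The C6 configuration of 14 is only a relay and is corrected in steps 10 and 11.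

Step 9
Reactants: 14 (3aR,8R,8aS)-8-hydroxy-3a,6-dimethyl-3,3a,4,7,8,8a-hexahydroazulen-1(2H)-one
Product: 15 (3R,3aS,4R,8aR)-6,8a-dimethyl-3-(propan-2-yl)-1,2,3,3a,4,5,8,8a-octahydroazulene-3,4-diol
Conditions: iPrMgCl (4 equiv), CeCl3 (anhydrous, 4 equiv), THF, −78 to −40 °C
Reagents that add atoms: isopropylmagnesium chloride, CC(C)[Mg]Cl
Why: Organocerium 1,2-addition suppresses enolisation and β-hydride reduction; the first equivalent only deprotonates the C6 hydroxyl. The nucleophile should enter C4 from the face opposite to the C5–C6 bond and to C15, so isopropyl ends up cis to H5 and the new hydroxyl cis to C15.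

Step 10
Reactants: 15 (3R,3aS,4R,8aR)-6,8a-dimethyl-3-(propan-2-yl)-1,2,3,3a,4,5,8,8a-octahydroazulene-3,4-diol
Product: 16 (3R,3aR,8aR)-3-hydroxy-6,8a-dimethyl-3-(propan-2-yl)-2,3,3a,5,8,8a-hexahydroazulen-4(1H)-one
Conditions: Dess–Martin periodinane, NaHCO3, CH2Cl2, 0 °C
Reagents that add atoms: none
Why: Dess–Martin oxidation of the only secondary alcohol; the tertiary C4 carbinol cannot be oxidised, and buffering avoids retro-aldol cleavage, epimerisation at C5 and migration of C8=C9 into conjugation.

Step 11
Reactants: 16 (3R,3aR,8aR)-3-hydroxy-6,8a-dimethyl-3-(propan-2-yl)-2,3,3a,5,8,8a-hexahydroazulen-4(1H)-one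
Product: 17 (3R,3aS,4S,8aR)-6,8a-dimethyl-3-(propan-2-yl)-1,2,3,3a,4,5,8,8a-octahydroazulene-3,4-diol
Conditions: Me4NBH(OAc)3 (5 equiv), MeCN/AcOH 1:1, −30 to 0 °C
Reagents that add atoms: none
Why: Evans–Saksena reduction: the C4 hydroxyl exchanges onto boron and hydride is delivered intramolecularly to the C6 carbonyl from the face on which the C4–O bond lies, which should give the 1,3-anti diol with the C6 hydroxyl cis to H5. The mildly acidic medium leaves the β,γ-alkene and C5 untouched.

Step 12
Reactants: 17 (3R,3aS,4S,8aR)-6,8a-dimethyl-3-(propan-2-yl)-1,2,3,3a,4,5,8,8a-octahydroazulene-3,4-diol; 18 (2E)-3-[4-(acetyloxy)phenyl]prop-2-enoic acid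
Product: 19 (3R,3aS,4S,8aR)-3-hydroxy-6,8a-dimethyl-3-(propan-2-yl)-1,2,3,3a,4,5,8,8a-octahydroazulen-4-yl (2E)-3-[4-(acetyloxy)phenyl]prop-2-enoate
Conditions: EDC·HCl, DMAP, CH2Cl2, 0 °C to rt
Reagents that add atoms: none
Why: Carbodiimide/DMAP (Steglich) esterification; only the secondary C6 hydroxyl is acylated, the tertiary C4 hydroxyl is inert, and the phenol of the acid is masked as its acetate to prevent self-condensation.

Step 13
Reactants: 19 (3R,3aS,4S,8aR)-3-hydroxy-6,8a-dimethyl-3-(propan-2-yl)-1,2,3,3a,4,5,8,8a-octahydroazulen-4-yl (2E)-3-[4-(acetyloxy)phenyl]prop-2-enoate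
Product: 20 (3R,3aS,4S,8aR)-3-hydroxy-6,8a-dimethyl-3-(propan-2-yl)-1,2,3,3a,4,5,8,8a-octahydroazulen-4-yl (2E)-3-(4-hydroxyphenyl)prop-2-enoate
Conditions: pyrrolidine (3 equiv), CH2Cl2, 0 °C
Reagents that add atoms: none
Why: Aminolysis of the aryl acetate, which is far more electrophilic than the hindered alkyl cinnamate; no stereocentre and neither alkene is touched.

## Compound list

1 | 3-methylcyclopent-2-en-1-one | CC1=CC(=O)CC1 | starting material
2 | 2-iodo-3-methylcyclopent-2-en-1-one | CC1=C(I)C(=O)CC1 | intermediate
3 | prop-2-yn-1-ol | C#CCO | starting material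
4 | 4-methyl-2,5-dihydro-1,2-oxamagnesole (cyclic Z-alkenylmagnesium alkoxide) | CC1=C[Mg]OC1 | intermediate (not isolated)
5 | (2Z)-3-iodo-2-methylprop-2-en-1-ol | OC/C(C)=C\I | intermediate
6 | [(1R,2R)-2-iodo-1-methylcyclopropyl]methanol | I[C@@H]1C[C@]1(C)CO | intermediate
7 | (1R,2R)-2-iodo-1-methylcyclopropane-1-carbaldehyde | I[C@@H]1C[C@]1(C)C=O | intermediate
8 | (1R,2R)-1-ethenyl-2-iodo-1-methylcyclopropane | I[C@@H]1C[C@]1(C)C=C | intermediate
9 | [(1R,2S)-2-ethenyl-2-methylcyclopropyl]lithium | [Li][C@@H]1C[C@]1(C)C=C | intermediate (not isolated)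
10 | chlorido[(1R,2R)-2-ethenyl-2-methylcyclopropyl]zinc | Cl[Zn][C@@H]1C[C@]1(C)C=C | intermediate (not isolated)
11 | 2-[(1R,2R)-2-ethenyl-2-methylcyclopropyl]-3-methylcyclopent-2-en-1-one | CC1=C([C@@H]2C[C@]2(C)C=C)C(=O)CC1 | intermediate
12 | (3aR)-3a,6-dimethyl-2,3,3a,4-tetrahydroazulen-1(7H)-one | CC1=CC[C@@]2(C)CCC(=O)C2=CC1 | intermediate
13 | (3aR,8R,8aR)-3a,6-dimethyl-8-(4,4,5,5-tetramethyl-1,3,2-dioxaborolan-2-yl)-3,3a,4,7,8,8a-hexahydroazulen-1(2H)-one | CC1=CC[C@@]2(C)CCC(=O)[C@@H]2[C@H](B3OC(C)(C)C(C)(C)O3)C1 | intermediate (not isolated)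
14 | (3aR,8R,8aS)-8-hydroxy-3a,6-dimethyl-3,3a,4,7,8,8a-hexahydroazulen-1(2H)-one | CC1=CC[C@@]2(C)CCC(=O)[C@@H]2[C@H](O)C1 | intermediate
15 | (3R,3aS,4R,8aR)-6,8a-dimethyl-3-(propan-2-yl)-1,2,3,3a,4,5,8,8a-octahydroazulene-3,4-diol | CC1=CC[C@@]2(C)CC[C@@](O)(C(C)C)[C@@H]2[C@H](O)C1 | intermediate
16 | (3R,3aR,8aR)-3-hydroxy-6,8a-dimethyl-3-(propan-2-yl)-2,3,3a,5,8,8a-hexahydroazulen-4(1H)-one | CC1=CC[C@@]2(C)CC[C@@](O)(C(C)C)[C@@H]2C(=O)C1 | intermediate
17 | (3R,3aS,4S,8aR)-6,8a-dimethyl-3-(propan-2-yl)-1,2,3,3a,4,5,8,8a-octahydroazulene-3,4-diol | CC1=CC[C@@]2(C)CC[C@@](O)(C(C)C)[C@@H]2[C@@H](O)C1 | intermediate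
18 | (2E)-3-[4-(acetyloxy)phenyl]prop-2-enoic acid | CC(=O)Oc1ccc(/C=C/C(=O)O)cc1 | starting material
19 | (3R,3aS,4S,8aR)-3-hydroxy-6,8a-dimethyl-3-(propan-2-yl)-1,2,3,3a,4,5,8,8a-octahydroazulen-4-yl (2E)-3-[4-(acetyloxy)phenyl]prop-2-enoate | CC1=CC[C@@]2(C)CC[C@@](O)(C(C)C)[C@@H]2[C@@H](OC(=O)/C=C/c2ccc(OC(C)=O)cc2)C1 | intermediate
20 | (3R,3aS,4S,8aR)-3-hydroxy-6,8a-dimethyl-3-(propan-2-yl)-1,2,3,3a,4,5,8,8a-octahydroazulen-4-yl (2E)-3-(4-hydroxyphenyl)prop-2-enoate | CC1=CC[C@@]2(C)CC[C@@](O)(C(C)C)[C@@H]2[C@@H](OC(=O)/C=C/c2ccc(O)cc2)C1 | target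

## Step count and least certain steps

Total step count: 13. Longest linear sequence: 12 steps (steps 2 to 13, from 3); step 1 is a one-step side branch that joins in step 6.

**Step 7 (key step).** The rearrangement may be slow because the C15 methyl points inward in the boat transition state. At the temperature then needed, homolytic opening of the doubly allylic cyclopropane bond can compete and scramble the cyclopropane configuration, which would erode the enantiomeric purity at C1. Long heating may also move the skipped diene into conjugation. The fallback replaces sigmatropic ring formation by ring-closing metathesis; it sets out from 1 and comes back at 14. Hosomi–Sakurai conjugate allylation of 1 (allyltrimethylsilane, TiCl4, CH2Cl2, −78 °C) and trapping of the titanium enolate with 3-methylbut-3-enal should give, as a racemate, the aldol (2S,3R)-2-[(1R)-1-hydroxy-3-methylbut-3-en-1-yl]-3-methyl-3-(prop-2-en-1-yl)cyclopentan-1-one F1, the aldehyde entering C5 anti to the larger allyl group. Ring-closing metathesis with the second-generation Grubbs catalyst closes C8=C9 to racemic 14. A lipase (Candida antarctica lipase B, vinyl acetate) then separates the enantiomers by acylation: 14 is collected directly or as its acetate (3aR,8R,8aS)-3a,6-dimethyl-1-oxo-1,2,3,3a,4,7,8,8a-octahydroazulen-8-yl acetate F2, which the same lipase methanolyses, and the mirror-image alcohol (3aS,8S,8aR)-8-hydroxy-3a,6-dimethyl-3,3a,4,7,8,8a-hexahydroazulen-1(2H)-one F3 is discarded.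

**Step 8.** Three things may go wrong: weak facial discrimination by the catalyst on this hindered exocyclic enone, base-mediated migration of the skipped diene into conjugation before borylation, and protonation of the enolate from the wrong face or later epimerisation at C5, which would give the cis ring fusion. The fallback uses thermodynamic instead of kinetic control at C5; it sets out from 12 and comes back at 17.
- Borylation with the mirror-image ligand and oxidation should give the C6 epimeric alcohol, expected from kinetic protonation as the cis-fused (3aR,8S,8aR)-8-hydroxy-3a,6-dimethyl-3,3a,4,7,8,8a-hexahydroazulen-1(2H)-one F4.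
- Silylation (Et3SiCl, imidazole) gives (3aR,8S,8aR)-3a,6-dimethyl-8-[(triethylsilyl)oxy]-3,3a,4,7,8,8a-hexahydroazulen-1(2H)-one F5.
- Equilibration at C5 with DBU should move H5 trans to C15, where the C4 carbonyl carbon and the C6 silyloxy group are trans on the seven-membered ring, giving (3aR,8S,8aS)-3a,6-dimethyl-8-[(triethylsilyl)oxy]-3,3a,4,7,8,8a-hexahydroazulen-1(2H)-one F6.
- Isopropylcerium addition as in step 9 gives (3R,3aS,4S,8aR)-6,8a-dimethyl-3-(propan-2-yl)-4-[(triethylsilyl)oxy]-1,2,3,3a,4,5,8,8a-octahydroazulen-3-ol F7.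
- Bu4NF removes the silyl group to give 17, which makes steps 10 and 11 unnecessary.

**Step 9.** Enolisation or β-hydride reduction by the secondary organometallic may outrun addition to the hindered ketone, and the metal alkoxide of the aldol may undergo retro-aldol ring opening. The fallback uses an sp2 nucleophile on the protected aldol; it sets out from 14 and comes back at 15.
- Silylation gives (3aR,8R,8aS)-3a,6-dimethyl-8-[(triethylsilyl)oxy]-3,3a,4,7,8,8a-hexahydroazulen-1(2H)-one F8.
- Isopropenylmagnesium bromide/CeCl3 adds from the same face to give (3S,3aS,4R,8aR)-6,8a-dimethyl-3-(prop-1-en-2-yl)-4-[(triethylsilyl)oxy]-1,2,3,3a,4,5,8,8a-octahydroazulen-3-ol F9.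
- Hydrogenation with RhCl(PPh3)3/H2 reduces the 1,1-disubstituted alkene faster than the trisubstituted C8=C9 and gives (3R,3aS,4R,8aR)-6,8a-dimethyl-3-(propan-2-yl)-4-[(triethylsilyl)oxy]-1,2,3,3a,4,5,8,8a-octahydroazulen-3-ol F10.
- Bu4NF gives 15.

**Step 6.** Transmetalation and reductive elimination between two hindered partners may be slow, so that protodemetalation or homocoupling of the cyclopropylzinc takes over, and material may be lost through the volatility of 8. The fallback couples first and cyclopropanates afterwards; it sets out from 4 and 2 and comes back at 11.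
- Quenching chelate 4 with Bu3SnCl gives (2Z)-2-methyl-3-(tributylstannyl)prop-2-en-1-ol F11.
- Stille coupling with 2 (Pd2(dba)3, AsPh3, CuI, NMP) gives 2-[(1Z)-3-hydroxy-2-methylprop-1-en-1-yl]-3-methylcyclopent-2-en-1-one F12.
- Directed asymmetric cyclopropanation as in step 3 gives 2-[(1R,2S)-2-(hydroxymethyl)-2-methylcyclopropyl]-3-methylcyclopent-2-en-1-one F13.
- Dess–Martin oxidation gives (1S,2R)-1-methyl-2-(2-methyl-5-oxocyclopent-1-en-1-yl)cyclopropane-1-carbaldehyde F14.
- Wittig methylenation of the aldehyde, which is more reactive than the hindered enone, gives 11.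

## Further compounds

F1 | step 7 | (2S,3R)-2-[(1R)-1-hydroxy-3-methylbut-3-en-1-yl]-3-methyl-3-(prop-2-en-1-yl)cyclopentan-1-one | C=CC[C@@]1(C)CCC(=O)[C@@H]1[C@H](O)CC(C)=C
F2 | step 7 | (3aR,8R,8aS)-3a,6-dimethyl-1-oxo-1,2,3,3a,4,7,8,8a-octahydroazulen-8-yl acetate | CC1=CC[C@@]2(C)CCC(=O)[C@@H]2[C@H](OC(C)=O)C1
F3 | step 7 | (3aS,8S,8aR)-8-hydroxy-3a,6-dimethyl-3,3a,4,7,8,8a-hexahydroazulen-1(2H)-one | CC1=CC[C@]2(C)CCC(=O)[C@H]2[C@@H](O)C1
F4 | step 8 | (3aR,8S,8aR)-8-hydroxy-3a,6-dimethyl-3,3a,4,7,8,8a-hexahydroazulen-1(2H)-one | CC1=CC[C@@]2(C)CCC(=O)[C@H]2[C@@H](O)C1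
F5 | step 8 | (3aR,8S,8aR)-3a,6-dimethyl-8-[(triethylsilyl)oxy]-3,3a,4,7,8,8a-hexahydroazulen-1(2H)-one | CC1=CC[C@@]2(C)CCC(=O)[C@H]2[C@@H](O[Si](CC)(CC)CC)C1
F6 | step 8 | (3aR,8S,8aS)-3a,6-dimethyl-8-[(triethylsilyl)oxy]-3,3a,4,7,8,8a-hexahydroazulen-1(2H)-one | CC1=CC[C@@]2(C)CCC(=O)[C@@H]2[C@@H](O[Si](CC)(CC)CC)C1
F7 | step 8 | (3R,3aS,4S,8aR)-6,8a-dimethyl-3-(propan-2-yl)-4-[(triethylsilyl)oxy]-1,2,3,3a,4,5,8,8a-octahydroazulen-3-ol | CC1=CC[C@@]2(C)CC[C@@](O)(C(C)C)[C@@H]2[C@@H](O[Si](CC)(CC)CC)C1
F8 | step 9 | (3aR,8R,8aS)-3a,6-dimethyl-8-[(triethylsilyl)oxy]-3,3a,4,7,8,8a-hexahydroazulen-1(2H)-one | CC1=CC[C@@]2(C)CCC(=O)[C@@H]2[C@H](O[Si](CC)(CC)CC)C1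
F9 | step 9 | (3S,3aS,4R,8aR)-6,8a-dimethyl-3-(prop-1-en-2-yl)-4-[(triethylsilyl)oxy]-1,2,3,3a,4,5,8,8a-octahydroazulen-3-ol | CC1=CC[C@@]2(C)CC[C@@](O)(C(C)=C)[C@@H]2[C@H](O[Si](CC)(CC)CC)C1
F10 | step 9 | (3R,3aS,4R,8aR)-6,8a-dimethyl-3-(propan-2-yl)-4-[(triethylsilyl)oxy]-1,2,3,3a,4,5,8,8a-octahydroazulen-3-ol | CC1=CC[C@@]2(C)CC[C@@](O)(C(C)C)[C@@H]2[C@H](O[Si](CC)(CC)CC)C1
F11 | step 6 | (2Z)-2-methyl-3-(tributylstannyl)prop-2-en-1-ol | OC/C(C)=C\[Sn](CCCC)(CCCC)CCCC
F12 | step 6 | 2-[(1Z)-3-hydroxy-2-methylprop-1-en-1-yl]-3-methylcyclopent-2-en-1-one | OC/C(C)=C\C1=C(C)CCC1=O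
F13 | step 6 | 2-[(1R,2S)-2-(hydroxymethyl)-2-methylcyclopropyl]-3-methylcyclopent-2-en-1-one | CC1=C([C@@H]2C[C@]2(C)CO)C(=O)CC1
F14 | step 6 | (1S,2R)-1-methyl-2-(2-methyl-5-oxocyclopent-1-en-1-yl)cyclopropane-1-carbaldehyde | CC1=C([C@@H]2C[C@]2(C)C=O)C(=O)CC1
A1 | alternative 1 | (2S,3R)-2-[(1S)-1-hydroxy-3-methylbut-3-en-1-yl]-3-methyl-3-(prop-2-en-1-yl)cyclopentan-1-one | C=CC[C@@]1(C)CCC(=O)[C@@H]1[C@@H](O)CC(C)=C
A2 | alternative 1 | (3aR,8S,8aS)-8-hydroxy-3a,6-dimethyl-3,3a,4,7,8,8a-hexahydroazulen-1(2H)-one | CC1=CC[C@@]2(C)CCC(=O)[C@@H]2[C@@H](O)C1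
A3 | alternative 2 | 1-methoxy-2,5-dimethylbenzene | COc1cc(C)ccc1C
A4 | alternative 2 | 3,6-dimethylcyclohepta-2,5-dien-1-one | CC1=CCC(C)=CC(=O)C1
A5 | alternative 2 | (3R,3aS,8aR)-3-hydroxy-6,8a-dimethyl-3-(propan-2-yl)-2,3,3a,5,8,8a-hexahydroazulen-4(1H)-one (cis-fused C5 epimer of 16) | CC1=CC[C@@]2(C)CC[C@@](O)(C(C)C)[C@H]2C(=O)C1
A6 | alternative 3 | 4a,7-dimethyl-2-(propan-2-yl)-1,2-epoxy-1,2,3,4,4a,5,8,8a-octahydronaphthalen-8a-ol with epoxide oxygen, 8a-hydroxyl and 4a-methyl on one face | CC1=CC[C@@]2(C)CC[C@]3(C(C)C)O[C@@H]3[C@@]2(O)C1
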